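**Strategy.** Numbering follows the spiro[5.5]undecane name of the target (C1 CMe2, C2 CHBr, C3 CHOH, C5 C=CH2, C6 spiro). Ring A hides a 3-alkoxycyclohexanone: C5 (a ketone until step 5) and the carbinol carbon C3 are 1,3-related across C4. Ring A is therefore cut at C2–C3 and C1–C6. A spirocyclic 3-alkoxycyclobutanone, made by ketene [2+2] cycloaddition, is opened by SnCl4 to a 1,4-zwitterion (enolate at C6, oxocarbenium ion at C3) that adds across 1-bromo-2-methylprop-1-ene. One operation closes ring A, joins the two quaternary carbons and brings in the C2 bromine. A chiral O-substituent controls ring A; ring B is then desymmetrised and halogenated, and C3 is inverted last.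

Key step: step 4

Remark: compounds 1, 2, 4 and 8 are taken as commercial; the sense of arm selection by the chiral lithium amide in step 7 is assumed by analogy with 4-tert-butylcyclohexanone.

Step 1
Reactants: 1 (1S)-1-(naphthalen-2-yl)ethan-1-ol; 2 butyl vinyl ether
Product: 3 2-[(1S)-1-(ethenyloxy)ethyl]naphthalene
Conditions: Pd(OCOCF3)2 (1 mol %), 4,7-diphenyl-1,10-phenanthroline (1 mol %), Et3N (cat.), neat 2 (excess), 75 °C
Reagents that add atoms: none
Why: Palladium-catalysed transfer vinylation (transetherification) moves the vinyl group of 2 to the secondary alcohol under non-acidic conditions and leaves the stereocentre untouched.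

Step 2
Reactants: 4 1,4-dioxaspiro[4.5]decane-8-carboxylic acid
Product: 5 1,4-dioxaspiro[4.5]decane-8-carbonyl chloride
Conditions: (COCl)2, DMF (cat.), CH2Cl2, 0 °C to rt
Reagents that add atoms: oxalyl chloride, O=C(Cl)C(=O)Cl
Why: Acid chloride formation through the Vilsmeier-type chloroiminium catalyst; the dioxolane should survive the anhydrous medium.

Step 3
Reactants: 5 1,4-dioxaspiro[4.5]decane-8-carbonyl chloride; 3 2-[(1S)-1-(ethenyloxy)ethyl]naphthalene
Product: 7 3-[(1S)-1-(naphthalen-2-yl)ethoxy]-8,11-dioxadispiro[3.2.4^7.2^4]tridecan-1-one (cyclobutanone spiro-fused to ring B; both epimers at the alkoxy carbon), via ketene 6 (not isolated)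
Conditions: Et3N, MeCN, 80 °C (sealed tube)
Reagents that add atoms: none
Why: Dehydrochlorination gives dialkylketene 6, which undergoes thermal ketene–enol ether [2+2] cycloaddition with the CH2 terminus of 3 bonding to the ketene carbonyl carbon; the alkoxy-bearing carbon forms as both epimers, which is harmless because it becomes planar in step 4.

Step 4
Reactants: 7 spiro 3-alkoxycyclobutanone; 8 1-bromo-2-methylprop-1-ene
Product: 10 (2R,3R)-2-bromo-1,1-dimethyl-3-[(1S)-1-(naphthalen-2-yl)ethoxy]spiro[5.5]undecane-5,9-dione 9-ethylene ketal, via enolate–oxocarbenium zwitterion 9 (not isolated)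
Conditions: SnCl4 (1.2 equiv), 8 (10 equiv), CH2Cl2, −78 to −40 °C; chromatography
Reagents that add atoms: none
Why: Proposed new method: SnCl4 on the ketone of 7 triggers push–pull cleavage of the bond between the quaternary carbon and the alkoxy-bearing carbon and gives zwitterion 9 (tin enolate at the future C6, O-alkyl oxocarbenium ion at the future C3); the CHBr terminus of 8 attacks the oxocarbenium carbon (C2–C3 bond, Markovnikov, bromine-bridged tertiary cation at C1) and the enolate carbon then closes onto C1 (C1–C6 bond). The closest known reaction type is the SnCl4-catalysed formal [4+2] cycloaddition of 3-alkoxycyclobutanones with allylsilanes and, intramolecularly, with tethered alkenes; a simple bromoalkene as the two-carbon partner has not been shown. Ring A closes in a 6-(enolendo)-exo-tet mode, and C6 is not yet a stereocentre because ring B is still symmetric. C3 is set by the (S)-1-(naphthalen-2-yl)ethyl group on the oxocarbenium oxygen (3R), and C2 by backside opening of the bromonium ion, which puts Br anti to the new C1–C6 bond, together with a chair transition state that keeps the alkoxy group equatorial (2,3-trans, 2R). The step needs C- instead of O-alkylation of the enolate and trapping of 9 by a weak π-nucleophile: O-alkylation to a tertiary enol ether is reversible under the Lewis acid, and 8 is used in tenfold excess as cosolvent. Diastereomers at C2/C3 should be separable because the auxiliary makes them diastereomeric.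

Step 5
Reactants: 10 spiro keto ketal
Product: 11 (2R,3R)-2-bromo-1,1-dimethyl-5-methylidene-3-[(1S)-1-(naphthalen-2-yl)ethoxy]spiro[5.5]undecan-9-one ethylene ketal
Conditions: Tebbe reagent Cp2Ti(μ-CH2)(μ-Cl)AlMe2, pyridine (cat.), THF/toluene, −40 °C to rt
Reagents that add atoms: Tebbe reagent, C[Al-]1(C)C[Ti](C2C=CC=C2)(C2C=CC=C2)[Cl+]1
Why: Tebbe methylenation; the non-basic titanium methylidene olefinates the hindered ketone next to the quaternary carbon without β-elimination of the alkoxy group.

Step 6
Reactants: 11 methylidene ketal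
Product: 12 (2R,3R)-2-bromo-1,1-dimethyl-5-methylidene-3-[(1S)-1-(naphthalen-2-yl)ethoxy]spiro[5.5]undecan-9-one
Conditions: 2 M aq. HCl, THF, rt
Reagents that add atoms: water, O
Why: Acid-catalysed ketal hydrolysis frees the ring B ketone; the ether and the 1,1-disubstituted alkene should tolerate dilute acid at room temperature.

Step 7
Reactants: 12 ring B ketone
Product: 14 (2R,3R,6R)-2-bromo-1,1-dimethyl-5-methylidene-3-[(1S)-1-(naphthalen-2-yl)ethoxy]-9-(trimethylsilyloxy)spiro[5.5]undec-8-ene, via lithium enolate 13 (not isolated)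
Conditions: lithium (S,S)-bis(1-phenylethyl)amide (from the amine and n-BuLi), LiCl, Me3SiCl (in situ), THF, −100 °C
Reagents that add atoms: chlorotrimethylsilane, C[Si](C)(C)Cl
Why: Arm-selective deprotonation of the symmetric ring B ketone by a chiral lithium amide base with in situ silylation; the base should remove the axial α-hydrogen of one arm (ring B chair with C1 equatorial), and this choice of arm makes the spiro carbon C6 a stereocentre (6R).

Step 8
Reactants: 14 silyl enol ether
Product: 15 (2R,3R,6R,8R)-2,8-dibromo-1,1-dimethyl-5-methylidene-3-[(1S)-1-(naphthalen-2-yl)ethoxy]spiro[5.5]undecan-9-one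
Conditions: NBS, THF, −78 °C; chromatography
Reagents that add atoms: N-bromosuccinimide, O=C1CCC(=O)N1Br
Why: Electrophilic bromination of the silyl enol ether; bromine should enter C8 anti to the axial C5 substituent on C6, giving the equatorial bromide cis to C1, which is also the thermodynamically preferred epimer of this enolisable centre.

Step 9
Reactants: 15 ring B α-bromo ketone
Product: 16 (2R,3R,6R,8R)-2,8-dibromo-1,1,9-trimethyl-5-methylidene-3-[(1S)-1-(naphthalen-2-yl)ethoxy]spiro[5.5]undecan-9-ol (both C9 epimers)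
Conditions: MeMgBr, CeCl3, THF, −78 °C
Reagents that add atoms: methylmagnesium bromide, C[Mg]Br
Why: 1,2-Addition of the organocerium reagent to the enolisable α-bromo ketone; both C9 epimers are acceptable because C9 is ionised in step 10.

Step 10
Reactants: 16 tertiary bromohydrin
Product: 17 (2R,3R,6R,8R,9R)-2,8-dibromo-9-chloro-1,1,9-trimethyl-5-methylidene-3-[(1S)-1-(naphthalen-2-yl)ethoxy]spiro[5.5]undecane
Conditions: SOCl2, CH2Cl2, −40 to 0 °C
Reagents that add atoms: thionyl chloride, O=S(Cl)Cl
Why: SN1 substitution through the chlorosulfite with neighbouring-group participation: the C8 bromine bridges the tertiary cation on its own face and chloride opens the bromonium ion at C9 from the opposite face, which should set C9 (Cl trans to Br) from either epimer of 16.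

Step 11
Reactants: 17 bromochloride ether
Product: 18 (2R,3R,6R,8R,9R)-2,8-dibromo-9-chloro-1,1,9-trimethyl-5-methylidenespiro[5.5]undecan-3-ol (C3 epimer of the target)
Conditions: DDQ, CH2Cl2/pH 7 phosphate buffer, rt
Reagents that add atoms: none
Why: Oxidative cleavage of the naphthyl-substituted benzylic ether by DDQ (hydride abstraction, then hydrolysis of the oxocarbenium ion) frees the C3 alcohol under neutral conditions that spare the halides and the alkene.

Step 12
Reactants: 18 trans-bromohydrin
Product: 19 (2R,6R,8R,9R)-2,8-dibromo-9-chloro-1,1,9-trimethyl-5-methylidenespiro[5.5]undecan-3-one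
Conditions: Dess–Martin periodinane, CH2Cl2, 0 °C to rt
Reagents that add atoms: none
Why: Dess–Martin oxidation under non-basic conditions, which should avoid epimerisation at C2 and migration of the exocyclic alkene into conjugation.

Step 13
Reactants: 19 α-bromo ketone
Product: 20 (2R,3S,6R,8R,9R)-2,8-dibromo-9-chloro-1,1,9-trimethyl-5-methylidenespiro[5.5]undecan-3-ol (target)
Conditions: DIBAL-H (i-Bu2AlH), CH2Cl2, −78 °C
Reagents that add atoms: none
Why: Diastereoselective hydride reduction; the axial methyl group on C1 blocks axial approach to C3, so hydride should enter equatorially and give the axial alcohol cis to the equatorial C2 bromine (3S).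

**Compound list**

1 | (1S)-1-(naphthalen-2-yl)ethan-1-ol | C[C@H](O)c1ccc2ccccc2c1 | starting material
2 | butyl vinyl ether | CCCCOC=C | starting material
3 | 2-[(1S)-1-(ethenyloxy)ethyl]naphthalene | C=CO[C@@H](C)c1ccc2ccccc2c1 | intermediate
4 | 1,4-dioxaspiro[4.5]decane-8-carboxylic acid | OC(=O)C1CCC2(CC1)OCCO2 | starting material
5 | 1,4-dioxaspiro[4.5]decane-8-carbonyl chloride | ClC(=O)C1CCC2(CC1)OCCO2 | intermediate
6 | (1,4-dioxaspiro[4.5]decan-8-ylidene)methanone (ketene) | O=C=C1CCC2(CC1)OCCO2 | intermediate (not isolated)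
7 | 3-[(1S)-1-(naphthalen-2-yl)ethoxy]-8,11-dioxadispiro[3.2.4^7.2^4]tridecan-1-one, both epimers at the alkoxy carbon | O=C1CC(O[C@@H](C)c2ccc3ccccc3c2)C14CCC5(CC4)OCCO5 | intermediate
8 | 1-bromo-2-methylprop-1-ene | CC(C)=CBr | starting material
9 | enolate–oxocarbenium zwitterion from 7 (Lewis acid omitted) | [O-]C(CC=[O+][C@@H](C)c1ccc2ccccc2c1)=C1CCC2(CC1)OCCO2 | intermediate (not isolated)
10 | (2R,3R)-2-bromo-1,1-dimethyl-3-[(1S)-1-(naphthalen-2-yl)ethoxy]spiro[5.5]undecane-5,9-dione 9-ethylene ketal | O=C1C[C@@H](O[C@@H](C)c2ccc3ccccc3c2)[C@H](Br)C(C)(C)C14CCC5(CC4)OCCO5 | intermediate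
11 | (2R,3R)-2-bromo-1,1-dimethyl-5-methylidene-3-[(1S)-1-(naphthalen-2-yl)ethoxy]spiro[5.5]undecan-9-one ethylene ketal | C=C1C[C@@H](O[C@@H](C)c2ccc3ccccc3c2)[C@H](Br)C(C)(C)C14CCC5(CC4)OCCO5 | intermediate
12 | (2R,3R)-2-bromo-1,1-dimethyl-5-methylidene-3-[(1S)-1-(naphthalen-2-yl)ethoxy]spiro[5.5]undecan-9-one | C=C1C[C@@H](O[C@@H](C)c2ccc3ccccc3c2)[C@H](Br)C(C)(C)C14CCC(=O)CC4 | intermediate
13 | lithium enolate of 12 toward C8 (6R) | C=C1C[C@@H](O[C@@H](C)c2ccc3ccccc3c2)[C@H](Br)C(C)(C)[C@@]14CCC(O[Li])=CC4 | intermediate (not isolated)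
14 | (2R,3R,6R)-2-bromo-1,1-dimethyl-5-methylidene-3-[(1S)-1-(naphthalen-2-yl)ethoxy]-9-(trimethylsilyloxy)spiro[5.5]undec-8-ene | C=C1C[C@@H](O[C@@H](C)c2ccc3ccccc3c2)[C@H](Br)C(C)(C)[C@@]14CCC(O[Si](C)(C)C)=CC4 | intermediate
15 | (2R,3R,6R,8R)-2,8-dibromo-1,1-dimethyl-5-methylidene-3-[(1S)-1-(naphthalen-2-yl)ethoxy]spiro[5.5]undecan-9-one | C=C1C[C@@H](O[C@@H](C)c2ccc3ccccc3c2)[C@H](Br)C(C)(C)[C@@]14CCC(=O)[C@H](Br)C4 | intermediate
16 | (2R,3R,6R,8R)-2,8-dibromo-1,1,9-trimethyl-5-methylidene-3-[(1S)-1-(naphthalen-2-yl)ethoxy]spiro[5.5]undecan-9-ol, both C9 epimers | C=C1C[C@@H](O[C@@H](C)c2ccc3ccccc3c2)[C@H](Br)C(C)(C)[C@@]14CCC(C)(O)[C@H](Br)C4 | intermediate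
17 | (2R,3R,6R,8R,9R)-2,8-dibromo-9-chloro-1,1,9-trimethyl-5-methylidene-3-[(1S)-1-(naphthalen-2-yl)ethoxy]spiro[5.5]undecane | C=C1C[C@@H](O[C@@H](C)c2ccc3ccccc3c2)[C@H](Br)C(C)(C)[C@@]14CC[C@@](C)(Cl)[C@H](Br)C4 | intermediate
18 | (2R,3R,6R,8R,9R)-2,8-dibromo-9-chloro-1,1,9-trimethyl-5-methylidenespiro[5.5]undecan-3-ol | C=C1C[C@@H](O)[C@H](Br)C(C)(C)[C@@]12CC[C@@](C)(Cl)[C@H](Br)C2 | intermediate
19 | (2R,6R,8R,9R)-2,8-dibromo-9-chloro-1,1,9-trimethyl-5-methylidenespiro[5.5]undecan-3-one | C=C1CC(=O)[C@H](Br)C(C)(C)[C@@]12CC[C@@](C)(Cl)[C@H](Br)C2 | intermediate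
20 | (2R,3S,6R,8R,9R)-2,8-dibromo-9-chloro-1,1,9-trimethyl-5-methylidenespiro[5.5]undecan-3-ol | C=C1C[C@H](O)[C@H](Br)C(C)(C)[C@@]12CC[C@@](C)(Cl)[C@H](Br)C2 | target

**Totals.** Total step count: 13. Longest linear sequence: 12 steps (from 4 through steps 2–13; equally from 1 through steps 1 and 3–13).

**Steps most likely to fail**

Step 4 (Proposed new method). The zwitterion may decay before the weakly nucleophilic bromoalkene adds: by proton transfer, by loss of the 1-arylethyl cation from the oxocarbenium oxygen, or by ionisation of the dioxolane. The enolate may also close through oxygen, the alkoxy group may be eliminated from the β-alkoxy ketone, and the facial control by the auxiliary may be weak. Fallback (sets out from 7, returns at 10): the two bonds are made one after the other by known reaction types. SnCl4-promoted ring-opening allylation of 7 with (3-bromo-2-methylprop-2-en-1-yl)trimethylsilane (Hosomi–Sakurai addition to the same oxocarbenium ion, the acyclic course known for small silyl groups) should give the open-chain ketone (3R,4R)-4-bromo-1-(1,4-dioxaspiro[4.5]decan-8-yl)-5-methyl-3-[(1S)-1-(naphthalen-2-yl)ethoxy]hex-5-en-1-one F1. Markovnikov protonation of its isopropenyl group (TfOH, CH2Cl2, −40 °C) and capture of the tertiary cation by the ketone enol (cationic enol–olefin cyclisation) should then close C1–C6 and give 10.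

Step 7. The chiral base may discriminate poorly between the two ring B arms, because the axial C5 substituent on C6 sits over both axial α-hydrogens, or it may select the wrong arm. Fallback (sets out from 12, returns at 15): reagent control is replaced by separation and recycling. LDA/Me3SiCl should give 14 together with its arm isomer, the (2R,3R,6S) silyl enol ether F2; NBS converts the mixture into 15 and the (2R,3R,6S,8S) bromo ketone F3. Chromatography separates these diastereomers, and F3 is returned to 12 by Zn/AcOH debromination.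

Step 10. Ionisation of the deactivated β-bromo tertiary chlorosulfite may be slow, so elimination to alkenes, front-side collapse without bromine participation (loss of the trans relationship) or HCl addition to the exocyclic alkene may compete. Fallback (sets out from 14, returns at 17): the tertiary chloride is made by alkene bromochlorination instead of substitution. MeLi cleaves 14 to the lithium enolate, which PhNTf2 traps as the enol triflate F4; Fe(acac)3-catalysed coupling with MeMgBr gives the trisubstituted alkene F5. NBS/Me3SiCl (bromonium ion formed anti to the axial C5 substituent, chloride at the tertiary carbon, the ring alkene reacting before the hindered exocyclic one) should give 17.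

Further compounds
F1 | step 4 | (3R,4R)-4-bromo-1-(1,4-dioxaspiro[4.5]decan-8-yl)-5-methyl-3-[(1S)-1-(naphthalen-2-yl)ethoxy]hex-5-en-1-one | O=C(C1CCC2(CC1)OCCO2)C[C@@H](O[C@@H](C)c1ccc2ccccc2c1)[C@H](Br)C(C)=C
F2 | step 7 | (2R,3R,6S)-2-bromo-1,1-dimethyl-5-methylidene-3-[(1S)-1-(naphthalen-2-yl)ethoxy]-9-(trimethylsilyloxy)spiro[5.5]undec-8-ene | C=C1C[C@@H](O[C@@H](C)c2ccc3ccccc3c2)[C@H](Br)C(C)(C)[C@@]14CC=C(O[Si](C)(C)C)CC4
F3 | step 7 | (2R,3R,6S,8S)-2,8-dibromo-1,1-dimethyl-5-methylidene-3-[(1S)-1-(naphthalen-2-yl)ethoxy]spiro[5.5]undecan-9-one | C=C1C[C@@H](O[C@@H](C)c2ccc3ccccc3c2)[C@H](Br)C(C)(C)[C@@]14C[C@H](Br)C(=O)CC4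
F4 | step 10 | (2R,3R,6R)-2-bromo-1,1-dimethyl-5-methylidene-3-[(1S)-1-(naphthalen-2-yl)ethoxy]spiro[5.5]undec-8-en-9-yl trifluoromethanesulfonate | C=C1C[C@@H](O[C@@H](C)c2ccc3ccccc3c2)[C@H](Br)C(C)(C)[C@@]14CCC(OS(=O)(=O)C(F)(F)F)=CC4
F5 | step 10 | (2R,3R,6R)-2-bromo-1,1,9-trimethyl-5-methylidene-3-[(1S)-1-(naphthalen-2-yl)ethoxy]spiro[5.5]undec-8-ene | C=C1C[C@@H](O[C@@H](C)c2ccc3ccccc3c2)[C@H](Br)C(C)(C)[C@@]14CCC(C)=CC4
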